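Readings and results were generated by integration from invented constants; noise was put on by code.

96.2 min is the number we carry: the lifetime of the left-handed substrate, meaning the amount left at mid-run divided by its rate of loss, as read from the midnight run. The flask asked about is that same flask, followed on to 2.0 h.

common to all: left-handed substrate 0.10 M; right-handed substrate 0.10 M; gas 11 mM (held); catalyst 0.091 mol%
- midnight: the very flask that is asked about, followed so far
- flask: time 2.0 h

midnight run (percent of the left-handed substrate and right-handed substrate together charged)

| time / min | left-handed product / % |
|---|---|
| 5.00 | 1.7 |
| 10.0 | 4.3 |
| 15.0 | 5.8 |
| 20.0 | 8.8 |
| 25.0 | 10.8 |

(standard deviation of a reading: 0.3 percentage points)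

- catalyst is single-handed; left-handed substrate and right-handed substrate are mirror images of each other, charged as a racemate, each of them at the stated concentration
- at the start none of coupling partner is dissolved
- on the list of suspects stand: coupling partner + catalyst + left-handed substrate -> catalyst + left-handed product; coupling partner + catalyst + right-handed substrate -> catalyst + right-handed product; gas <-> coupling partner; left-handed product <-> right-handed product

- amount of left-handed product at 2.0 h, in percent of the left-handed substrate and right-handed substrate together charged
- the change that raises the amount of left-handed product at 2.0 h, in percent of the left-handed substrate and right-handed substrate together charged most ("none" if none brings more than 2 percentage points) (south-west / north / east / none)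
- amount of left-handed product at 2.0 h, in percent of the left-handed substrate and right-handed substrate together charged, after south-west

- south-west: doubling the saturation concentration of gas, all else as stated
- north: doubling the amount of catalyst, all else as stated
- east: doubling the transfer coefficient of the gas, all else as stated

Between 5.00 min and 25.0 min the left-handed product gains 9.1 percentage points, and the readings show no sag beyond their scatter. From above, the straight line reaches 54.6% at 2.0 h, but the left-handed substrate charged is 50.0% of the total, so, with the suspected step between the two products set aside, our ceiling is 50.0%.

From below, we let the rate fall in step with [left-handed substrate], the pseudo-first-order case, which is harsher than the straight line the readings show. That step stays set aside here too, since the right-handed product went unread. Then 2.0 h is 1.25 lifetimes. Counting the lifetime from the full charge gives a floor of 33.2%, and counting it from mid-run tightens that to 35.6%. We commit to that bracket.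

The forecast says 45% (range 39% to 49%), inside our bracket, and names south-west as best, “a narrow pick over east”, with 49.7% after it.

The flask gives 39.1%, above our floor and below our ceiling. Left-handed product is then still made 9.62 times faster than it is used up. The best change is south-west, with 8.8 points against 6.2 points for east and 4.5 points for north.

    coupling partner + catalyst + left-handed substrate → catalyst + left-handed product (k = 42000 L² mol⁻² min⁻¹)
    coupling partner + catalyst + right-handed substrate → catalyst + right-handed product (k = 18000 L² mol⁻² min⁻¹)
    gas ⇌ coupling partner, rate k3*(csat - [coupling partner]) (kL = 0.160 min⁻¹)
    left-handed product ⇌ right-handed product (k = 0.00180 min⁻¹)

For south-west we let the rate double, so we take the lifetime as 48.1 min, which puts the floor at 45.9%, and that flask gives 47.9%.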